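Follow one substrate molecule up 3 hops: reagent turns it into mono adduct, then bis adduct, then triple product. Each hop uses one reagent, so the molecule's chances depend on how much reagent has been used per substrate.

| flask | substrate | reagent | scavenger | remark | time |
|---|---|---|---|---|---|
| elm | 0.010 M | 0.0056 M (fed, over 80 s) | 0.012 M | run made earlier; the fed solution adds 0.10 times the starting volume |  |
| ash | 0.010 M | 0.022 M (fed, over 80 s) | 0.012 M | run made earlier; the fed solution adds 0.10 times the starting volume |  |
| dawn | 0.010 M | 0.00800 M (fed, over 80 s) | 0.0120 M | the fed solution adds 0.10 times the starting volume | 2.5 min |
| autumn | 0.010 M | 0.0300 M (fed, over 80 s) | 0.0120 M | the fed solution adds 0.10 times the starting volume | 2.5 min |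

- elm (time / s: triple product / %, mono adduct / %): 10.0: 0.5, 0.3; 15.0: 0, 1.3; 30.0: 0.6, 2.5; 60.0: 0.1, 8.8; 120: 0, 19.6
- ash (time / s: triple product / %, mono adduct / %): 10.0: 0.1, 0.9; 25.0: 0.3, 6.8; 50.0: 0.1, 18.6; 80.0: 2.0, 30.4; 120: 8.1, 33.9

(each reading ± 0.5 percentage points)

- charges are per starting volume, the dose included; the dosed solution carries all of it

- which of these holds the largest part of the substrate at the end of dawn (bis adduct / triple product / substrate / mono adduct)
- which of these holds the largest part of the substrate at the end of autumn (bis adduct / triple product / substrate / mono adduct)
- amount of triple product at the end of autumn, in percent of the substrate charged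

Early mono adduct gives the hop constant, since the fed reagent rises steadily and its running sum grows with the square of time. Ash at 25.0 s reads 0.791 M⁻¹ s⁻¹, and elm at 30.0 s reads 0.794 M⁻¹ s⁻¹. The two readings lie within their scatter of each other, and this reckoning assumes that the scavenger takes no reagent.

The time scales then form a ladder. In autumn, a substrate molecule under the whole charge waits about 46.3 s for a hop, which is shorter than the feed of 80 s. Next comes the life of reagent among the molecules that can hop, 126 s, taken as pseudo-first-order in reagent and equal in dawn and autumn; it is longer than the feed. The asked 150 s is longer still. In dawn, the wait of 174 s exceeds the asked time.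

Taking all hops as equally fast, this reckoning leaves 42.6% of the reagent in either flask. Autumn's figure is 1.72: the hop number, the reagent used divided by the substrate charged, which is the mean count of hops per substrate molecule when this reckoning lets triple product go on hopping. Dawn's is 0.459.

Hops fall at random, so the share with no hop is the exponential of minus the hop number, and each next share is the last one times the hop number over the rung reached. By this reckoning dawn keeps 63.2% as substrate. By this reckoning autumn gets 17.9% substrate, 30.8% mono adduct, 26.5% bis adduct and, as the rest, 24.9% triple product. In this reckoning mono and bis adduct tie at a hop number of 2, so its choice of mono adduct for autumn is a close one.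

The forecast gives substrate for dawn, mono adduct for autumn and 20% of triple product, a lower figure than this reckoning's 24.9%; of autumn it says “Mono narrowly leads, with moderate confidence”.

Autumn ends with bis adduct in front at 31.3%, mono adduct at 25.1% and triple product at 23.4%; dawn keeps 62.9% as substrate.

    substrate + reagent → mono adduct + released group (k = 0.860 M⁻¹ s⁻¹)
    reagent + mono adduct → bis adduct + released group (k = 1.00 M⁻¹ s⁻¹)
    reagent + bis adduct → triple product + released group (k = 0.670 M⁻¹ s⁻¹)
    substrate + released group ⇌ idle adduct, settled at all times (K = 97.0 M⁻¹)
    scavenger + released group → scavenged by-product (k = 33.0 M⁻¹ s⁻¹)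

Autumn's triple product stands at 23.4% through the slow addition of reagent together with the time allowed: dosed at once the flask gives 33.5%, and left ten times as long it gives 89.3%. In the reckoning, autumn's hop number of 1.72 gave 24.9% of triple product. The neighbour flask, autumn with 0.017 M of substrate, reckons to a hop number of 1.34 and so to 15.2% triple product, and that flask holds 14.6%.

The runs stem from a simulated flask with made-up constants.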